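**Retrosynthetic overview**
1. Feature: the methine C1 is bonded to ring C at the ring carbon flanked by both methoxy groups, which is the site n-BuLi deprotonates. C1-C2 links that carbon to C3, the benzylic CH2 of ring B (4-hydroxy-2-methoxyphenyl), so C1-C2 can be bought as the vinyl group of a vinylboronate.
2. Key disconnection: C1-ring C and C2-C3 are cut together, giving the ring C aryllithium (aldehyde masked as a dioxolane), vinylboronic acid pinacol ester and the ring B benzyl methyl carbonate. The forward three-component coupling sets C1 and leaves boron on it.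
3. C1-ring A (4-methoxyphenyl) is cut to that secondary benzylic boronate and 4-iodoanisole (Suzuki-Miyaura coupling with retention).
4. The E-alkene between ring C and ring D (4-hydroxyphenyl) is cut to the ring C aldehyde and a ring D benzylphosphonate (Horner-Wadsworth-Emmons). Both phenols travel as TIPS ethers and are freed last.
5. No ring is formed: the four benzene rings are bought and joined in the order C with B, then A, then D.

Key step: step 7

Assumption: the sense of induction of the MandyPhos-palladium catalyst with a benzyl electrophile cannot be derived from precedent, so the ligand antipode that gives (R)-14 is to be identified in a trial run (both antipodes are commercial), and the route is written for that antipode.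

Step 1
Reactants: 1 3,5-dimethoxybenzaldehyde
Product: 2 2-(3,5-dimethoxyphenyl)-1,3-dioxolane
Conditions: ethylene glycol, p-TsOH (cat.), toluene, reflux, Dean-Stark trap
Reagents that add atoms: ethylene glycol, OCCO
Why: Acid-catalysed acetalisation with azeotropic removal of water masks the aldehyde against n-BuLi and the aryllithium of step 7.

Step 2
Reactants: 3 4-hydroxy-2-methoxybenzaldehyde
Product: 4 2-methoxy-4-(triisopropylsilyloxy)benzaldehyde
Conditions: TIPSCl, imidazole, DMF, rt
Reagents that add atoms: triisopropylsilyl chloride, CC(C)[Si](Cl)(C(C)C)C(C)C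
Why: Silylation of the only hydroxyl group gives an aryl silyl ether bulky enough to withstand the hydride, alkoxide, Ag2O and dilute acid met later.

Step 3
Reactants: 4 2-methoxy-4-(triisopropylsilyloxy)benzaldehyde
Product: 5 [2-methoxy-4-(triisopropylsilyloxy)phenyl]methanol
Conditions: NaBH4, THF/MeOH, 0 °C
Reagents that add atoms: none
Why: Borohydride reduction of the aromatic aldehyde leaves the aryl silyl ether and the methyl ether untouched.

Step 4
Reactants: 5 [2-methoxy-4-(triisopropylsilyloxy)phenyl]methanol
Product: 6 2-methoxy-4-(triisopropylsilyloxy)benzyl methyl carbonate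
Conditions: ClCO2Me, pyridine, CH2Cl2, 0 °C
Reagents that add atoms: methyl chloroformate, COC(=O)Cl
Why: Acylation of the primary benzylic alcohol with a chloroformate under pyridine buffering gives the mixed carbonate without ionising the electron-rich benzylic position.

Step 5
Reactants: 7 4-hydroxybenzyl alcohol
Product: 9 diethyl (4-hydroxybenzyl)phosphonate, via p-quinone methide 8 (not isolated)
Conditions: P(OEt)3 (neat, excess), 150 °C
Reagents that add atoms: triethyl phosphite, CCOP(OCC)OCC
Why: On heating, the para-hydroxybenzyl alcohol loses water to 8, the phosphite adds to its exocyclic carbon, and dealkylation of the phosphonium ion (Michaelis-Arbuzov type) gives the phosphonate without a benzylic halide.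

Step 6
Reactants: 9 diethyl (4-hydroxybenzyl)phosphonate
Product: 10 diethyl [4-(triisopropylsilyloxy)benzyl]phosphonate
Conditions: TIPSCl, imidazole, DMF, rt
Reagents that add atoms: triisopropylsilyl chloride, CC(C)[Si](Cl)(C(C)C)C(C)C
Why: Silylation of the phenol removes the acidic proton that would otherwise consume base and deactivate the phosphonate carbanion in step 10.

Step 7
Reactants: 2 2-(3,5-dimethoxyphenyl)-1,3-dioxolane; 11 vinylboronic acid pinacol ester; 6 2-methoxy-4-(triisopropylsilyloxy)benzyl methyl carbonate
Product: 14 (R)-2-{1-[4-(1,3-dioxolan-2-yl)-2,6-dimethoxyphenyl]-3-[2-methoxy-4-(triisopropylsilyloxy)phenyl]propyl}-4,4,5,5-tetramethyl-1,3,2-dioxaborolane, via aryllithium 12 (not isolated), via lithium vinylboronate complex 13 (not isolated)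
Conditions: 2 (slight excess), n-BuLi (hexanes), THF, 0 °C, 2 h; 11, 0 °C to rt; evaporate, fresh THF; Pd(OAc)2 (3 mol %), MandyPhos ligand 1,1'-bis[bis(4-methoxy-3,5-dimethylphenyl)phosphino]-2,2'-bis[alpha-(dimethylamino)benzyl]ferrocene (single antipode, 3.6 mol %), 6, THF, 60 °C
Reagents that add atoms: n-butyllithium, [Li]CCCC (supplies only the lithium of 12 and 13; none of its atoms stays in 14)
Why: Proposed new method: n-BuLi removes the ring C proton between the two methoxy groups (directed ortho-metalation, halide-free), aryllithium 12 fills the empty orbital on boron of 11 to give boronate 13, and zerovalent palladium formed from Pd(OAc)2 ionises carbonate 6, with loss of CO2 and methoxide, to a cationic pi-benzyl complex of divalent palladium that binds the electron-rich vinyl group of 13. Ring C then shifts from boron to the boron-bearing alkene carbon C1 on the face opposite to palladium while palladium takes C2, and reductive elimination from the resulting alkyl(benzyl)palladium species joins C2 to the benzylic carbon C3, so the C1-ring C and C2-C3 bonds arise in one operation and no ring is closed. The closest known reaction types are the enantioselective palladium-catalysed conjunctive cross-coupling of vinylboron ate complexes with aryl triflates and propargylic carbonates (nickel with alkyl iodides) and the palladium-catalysed substitution of benzyl methyl carbonates under ferrocenyl diphosphine ligands, which shows that such carbonates ionise. The single new stereocentre C1 is controlled by the chiral ligand, which fixes the alkene face that palladium occupies and hence the opposite face that receives ring C, the ligand antipode being the one that leads to (R)-14. The step needs the metallate shift to outrun direct transfer of ring C or vinyl from boron to palladium and beta-hydride elimination, and the substrate helps because the two ortho-methoxy groups make ring C slow to transmetalate yet electron-rich enough to migrate readily, while the chelating diphosphine leaves no free site on the alkylpalladium species. Racemic background alkylation is excluded because a carbonate, unlike an electron-rich benzyl halide, does not react with 13 until palladium has ionised it.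

Step 8
Reactants: 14 (R)-secondary benzylic pinacol boronate; 15 4-iodoanisole
Product: 16 (S)-2-{3,5-dimethoxy-4-[1-(4-methoxyphenyl)-3-(2-methoxy-4-(triisopropylsilyloxy)phenyl)propyl]phenyl}-1,3-dioxolane
Conditions: Pd2(dba)3 (4 mol %), PPh3 (8 equiv per Pd), Ag2O (1.5 equiv), THF, 70 °C, sealed tube
Reagents that add atoms: none
Why: The Ag2O-promoted Suzuki-Miyaura coupling of enantioenriched secondary benzylic pinacol boronates with aryl iodides transfers carbon from boron to palladium through a closed oxygen-bridged transition state with retention, and the excess PPh3 keeps palladium saturated against beta-hydride elimination, so (R)-14 should map onto (S)-16, the descriptor changing only because ring A outranks C2 whereas boron did not.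

Step 9
Reactants: 16 (S)-diarylpropyl dioxolane
Product: 17 (S)-3,5-dimethoxy-4-{1-(4-methoxyphenyl)-3-[2-methoxy-4-(triisopropylsilyloxy)phenyl]propyl}benzaldehyde
Conditions: 1 M aq. HCl, THF, rt
Reagents that add atoms: water, O
Why: Mild aqueous acid hydrolyses the aryl dioxolane, while the aryl TIPS ether, the methyl ethers and the diarylmethine centre are inert under these conditions.

Step 10
Reactants: 17 (S)-aldehyde; 10 diethyl [4-(triisopropylsilyloxy)benzyl]phosphonate
Product: 18 {4-[(E)-2-(3,5-dimethoxy-4-{(S)-1-(4-methoxyphenyl)-3-[2-methoxy-4-(triisopropylsilyloxy)phenyl]propyl}phenyl)vinyl]phenoxy}triisopropylsilane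
Conditions: KOt-Bu (added last to 17 and 10), THF, 0 °C to rt
Reagents that add atoms: none
Why: Horner-Wadsworth-Emmons olefination of a non-enolisable aromatic aldehyde with a benzylic phosphonate adds reversibly and eliminates through the less crowded adduct to give the E-stilbene, and the C1-H bond is far too weakly acidic to be touched by tert-butoxide.

Step 11
Reactants: 18 bis-TIPS ether
Product: 19 4-{(S)-3-[4-((E)-4-hydroxystyryl)-2,6-dimethoxyphenyl]-3-(4-methoxyphenyl)propyl}-3-methoxyphenol (CNP0182684.1)
Conditions: TBAF, AcOH, THF, 0 °C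
Reagents that add atoms: none
Why: Fluoride cleaves both aryl Si-O bonds by forming the stronger Si-F bond, acetic acid buffering keeps the electron-rich stilbene phenoxides from oxidising, and neither C1 nor the E-alkene is affected.

**Compound list**
1 | 3,5-dimethoxybenzaldehyde | COc1cc(OC)cc(C=O)c1 | starting material
2 | 2-(3,5-dimethoxyphenyl)-1,3-dioxolane | COc1cc(OC)cc(C2OCCO2)c1 | intermediate
3 | 4-hydroxy-2-methoxybenzaldehyde | COc1cc(O)ccc1C=O | starting material
4 | 2-methoxy-4-(triisopropylsilyloxy)benzaldehyde | COc1cc(O[Si](C(C)C)(C(C)C)C(C)C)ccc1C=O | intermediate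
5 | [2-methoxy-4-(triisopropylsilyloxy)phenyl]methanol | COc1cc(O[Si](C(C)C)(C(C)C)C(C)C)ccc1CO | intermediate
6 | 2-methoxy-4-(triisopropylsilyloxy)benzyl methyl carbonate | COC(=O)OCc1ccc(O[Si](C(C)C)(C(C)C)C(C)C)cc1OC | intermediate
7 | 4-hydroxybenzyl alcohol | OCc1ccc(O)cc1 | starting material
8 | 4-methylenecyclohexa-2,5-dien-1-one (p-quinone methide, not isolated) | C=C1C=CC(=O)C=C1 | intermediate
9 | diethyl (4-hydroxybenzyl)phosphonate | CCOP(=O)(Cc1ccc(O)cc1)OCC | intermediate
10 | diethyl [4-(triisopropylsilyloxy)benzyl]phosphonate | CCOP(=O)(Cc1ccc(O[Si](C(C)C)(C(C)C)C(C)C)cc1)OCC | intermediate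
11 | vinylboronic acid pinacol ester | C=CB1OC(C)(C)C(C)(C)O1 | starting material
12 | [4-(1,3-dioxolan-2-yl)-2,6-dimethoxyphenyl]lithium (not isolated) | [Li]c1c(OC)cc(C2OCCO2)cc1OC | intermediate
13 | lithium [4-(1,3-dioxolan-2-yl)-2,6-dimethoxyphenyl](vinyl)(pinacolato)borate (not isolated) | [Li+].C=C[B-]1(c2c(OC)cc(C3OCCO3)cc2OC)OC(C)(C)C(C)(C)O1 | intermediate
14 | (R)-2-{1-[4-(1,3-dioxolan-2-yl)-2,6-dimethoxyphenyl]-3-[2-methoxy-4-(triisopropylsilyloxy)phenyl]propyl}-4,4,5,5-tetramethyl-1,3,2-dioxaborolane | CC1(C)OB([C@H](CCc2ccc(O[Si](C(C)C)(C(C)C)C(C)C)cc2OC)c2c(OC)cc(C3OCCO3)cc2OC)OC1(C)C | intermediate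
15 | 4-iodoanisole | COc1ccc(I)cc1 | starting material
16 | (S)-2-{3,5-dimethoxy-4-[1-(4-methoxyphenyl)-3-(2-methoxy-4-(triisopropylsilyloxy)phenyl)propyl]phenyl}-1,3-dioxolane | COc1ccc([C@H](CCc2ccc(O[Si](C(C)C)(C(C)C)C(C)C)cc2OC)c2c(OC)cc(C3OCCO3)cc2OC)cc1 | intermediate
17 | (S)-3,5-dimethoxy-4-{1-(4-methoxyphenyl)-3-[2-methoxy-4-(triisopropylsilyloxy)phenyl]propyl}benzaldehyde | COc1ccc([C@H](CCc2ccc(O[Si](C(C)C)(C(C)C)C(C)C)cc2OC)c2c(OC)cc(C=O)cc2OC)cc1 | intermediate
18 | (S,E)-bis(triisopropylsilyl) ether of the target | COc1ccc([C@H](CCc2ccc(O[Si](C(C)C)(C(C)C)C(C)C)cc2OC)c2c(OC)cc(/C=C/c3ccc(O[Si](C(C)C)(C(C)C)C(C)C)cc3)cc2OC)cc1 | intermediate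
19 | 4-{(S)-3-[4-((E)-4-hydroxystyryl)-2,6-dimethoxyphenyl]-3-(4-methoxyphenyl)propyl}-3-methoxyphenol | COc1ccc([C@H](CCc2ccc(O)cc2OC)c2c(OC)cc(/C=C/c3ccc(O)cc3)cc2OC)cc1 | target

**Total step count:** 11
**Longest linear sequence:** 8 steps (steps 2, 3, 4, 7, 8, 9, 10, 11; 3 to 19)

**Steps most likely to fail**

**1. Step 7.** Several processes could compete with the intended coupling:
- Ionisation of the carbonate may be slow.
- The pi-benzyl cation may be captured by the released methoxide.
- Ring C or vinyl may pass directly from boron to palladium.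
- Beta-hydride elimination may precede the sp3-sp3 reductive elimination.
- The boronate alkene may attack the benzyl ligand from outside the metal, with poor facial selectivity.

Fallback (from 2 and 4, back at 14): sparteine-mediated lithiation-borylation, a known stereospecific homologation of aryl pinacol boronates.
- Compound 2 is lithiated as in step 7 and quenched with 2-isopropoxy-4,4,5,5-tetramethyl-1,3,2-dioxaborolane to give 2-[4-(1,3-dioxolan-2-yl)-2,6-dimethoxyphenyl]-4,4,5,5-tetramethyl-1,3,2-dioxaborolane F1.
- Aldehyde 4 undergoes a Wittig reaction with Ph3P=CHCO2Et to give ethyl (E)-3-[2-methoxy-4-(triisopropylsilyloxy)phenyl]acrylate F2.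
- Hydrogenation (H2, Pd/C, EtOAc) gives ethyl 3-[2-methoxy-4-(triisopropylsilyloxy)phenyl]propanoate F3.
- Reduction (i-Bu2AlH, CH2Cl2) gives 3-[2-methoxy-4-(triisopropylsilyloxy)phenyl]propan-1-ol F4.
- Carbamoylation (N,N-diisopropylcarbamoyl chloride, Et3N, CH2Cl2, reflux) gives 3-[2-methoxy-4-(triisopropylsilyloxy)phenyl]propyl N,N-diisopropylcarbamate F5.
- s-BuLi with (-)-sparteine (Et2O, -78 °C) removes the pro-S proton next to oxygen to give the (S)-alpha-lithiated carbamate F6.
- Boronate F1 is captured with retention to give the (S)-lithium boronate complex F7.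
- MgBr2·OEt2 at reflux drives migration of ring C with inversion and loss of the carbamate, which should give (R)-14.

**2. Step 8.** Boron-to-palladium transfer at a carbon flanked by two ortho-methoxy groups may be slow. Protodeboronation, beta-hydride elimination or erosion of stereochemical fidelity could then compete.

Fallback (from 14, back at 16): the C1-ring A bond is made without a transition metal, by a second 1,2-metallate shift.
- 4-Bromophenol is treated with t-BuLi (3 equiv, THF, -78 °C) to give lithium 4-lithiophenolate F8.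
- F8 adds to 14 to give the dilithium (4-oxidophenyl)boronate complex F9.
- Ph3BiF2 activates the phenolate oxygen, C1 migrates from boron to the ipso carbon with retention, and loss of the boryl group restores the aromatic ring. This gives (S)-4-{1-[4-(1,3-dioxolan-2-yl)-2,6-dimethoxyphenyl]-3-[2-methoxy-4-(triisopropylsilyloxy)phenyl]propyl}phenol F10.
- The only free hydroxyl group of F10 is methylated (MeI, K2CO3, acetone, rt) to give 16.

**3. Step 10.** tert-Butoxide may attack silicon of the phosphonate's aryl silyl ether faster than olefination proceeds. This would leave a phenoxide-bearing phosphonate that deprotonates and adds sluggishly. Incomplete E selectivity is a lesser concern.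

Fallback (from 17, back at 19): the alkene is built by methylenation and a Mizoroki-Heck reaction, which also makes steps 5 and 6 unnecessary.
- Wittig methylenation of 17 (MePPh3Br, KOt-Bu, THF) gives (S)-triisopropyl{3-methoxy-4-[3-(2,6-dimethoxy-4-vinylphenyl)-3-(4-methoxyphenyl)propyl]phenoxy}silane F11.
- Heck coupling with 4-iodophenol (Pd(OAc)2, P(o-tol)3, Et3N, DMF, 100 °C) gives the (S,E)-ring B mono-TIPS ether of the target F12.
- F12 is desilylated under the conditions of step 11 to give 19.

**Further compounds**
F1 | step 7 | 2-[4-(1,3-dioxolan-2-yl)-2,6-dimethoxyphenyl]-4,4,5,5-tetramethyl-1,3,2-dioxaborolane | COc1cc(C2OCCO2)cc(OC)c1B1OC(C)(C)C(C)(C)O1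
F2 | step 7 | ethyl (E)-3-[2-methoxy-4-(triisopropylsilyloxy)phenyl]acrylate | CCOC(=O)/C=C/c1ccc(O[Si](C(C)C)(C(C)C)C(C)C)cc1OC
F3 | step 7 | ethyl 3-[2-methoxy-4-(triisopropylsilyloxy)phenyl]propanoate | CCOC(=O)CCc1ccc(O[Si](C(C)C)(C(C)C)C(C)C)cc1OC
F4 | step 7 | 3-[2-methoxy-4-(triisopropylsilyloxy)phenyl]propan-1-ol | OCCCc1ccc(O[Si](C(C)C)(C(C)C)C(C)C)cc1OC
F5 | step 7 | 3-[2-methoxy-4-(triisopropylsilyloxy)phenyl]propyl N,N-diisopropylcarbamate | CC(C)N(C(C)C)C(=O)OCCCc1ccc(O[Si](C(C)C)(C(C)C)C(C)C)cc1OC
F6 | step 7 | (S)-alpha-lithiated carbamate | [Li][C@H](OC(=O)N(C(C)C)C(C)C)CCc1ccc(O[Si](C(C)C)(C(C)C)C(C)C)cc1OC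
F7 | step 7 | (S)-lithium boronate complex | [Li+].CC1(C)O[B-](c2c(OC)cc(C3OCCO3)cc2OC)([C@H](OC(=O)N(C(C)C)C(C)C)CCc2ccc(O[Si](C(C)C)(C(C)C)C(C)C)cc2OC)OC1(C)C
F8 | step 8 | lithium 4-lithiophenolate | [Li+].[Li]c1ccc([O-])cc1
F9 | step 8 | dilithium (4-oxidophenyl)boronate complex | [Li+].[Li+].CC1(C)O[B-](c2ccc([O-])cc2)([C@H](CCc2ccc(O[Si](C(C)C)(C(C)C)C(C)C)cc2OC)c2c(OC)cc(C3OCCO3)cc2OC)OC1(C)C
F10 | step 8 | (S)-4-{1-[4-(1,3-dioxolan-2-yl)-2,6-dimethoxyphenyl]-3-[2-methoxy-4-(triisopropylsilyloxy)phenyl]propyl}phenol | Oc1ccc([C@H](CCc2ccc(O[Si](C(C)C)(C(C)C)C(C)C)cc2OC)c2c(OC)cc(C3OCCO3)cc2OC)cc1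
F11 | step 10 | (S)-triisopropyl{3-methoxy-4-[3-(2,6-dimethoxy-4-vinylphenyl)-3-(4-methoxyphenyl)propyl]phenoxy}silane | COc1ccc([C@H](CCc2ccc(O[Si](C(C)C)(C(C)C)C(C)C)cc2OC)c2c(OC)cc(C=C)cc2OC)cc1
F12 | step 10 | (S,E)-ring B mono-TIPS ether of the target | COc1ccc([C@H](CCc2ccc(O[Si](C(C)C)(C(C)C)C(C)C)cc2OC)c2c(OC)cc(/C=C/c3ccc(O)cc3)cc2OC)cc1
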